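**Retrosynthetic overview**

1. Numbering: O1, C2 (aryl), C3 (methyl), C3a (allyl), C4–C7, C7a; ring A is the tetrahydrofuran O1–C2–C3–C3a–C7a and ring B the carbocycle C3a–C4–C5–C6–C7–C7a. The enabling feature is that the C6 ketone of ring B is cross-conjugated between a vinylogous ester arm (O1–C7a=C7) and an α-methoxy enone arm (C4=C5–OMe), so C3a is the vinylogous γ-carbon of C6=O and C4 is a formyl-level CH between C3a and the activated C5.
2. Ring B is therefore cut at C3a–C4 and C4=C5: a (5+1) annulation of the seco vinylogous ester 9 with a formamide acetal, closing by 6π-electrocyclisation of a trienolate and loss of HNMe2. This forms ring B last and sets the quaternary C3a.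
3. Ring A is closed for the final time just before, by 5-exo-dig oxa-Michael addition of the C2 hydroxyl to ynone 8, which comes from alkynol 7 and a methoxyacetyl Weinreb amide.
4. Alkynol 7 comes from trans-lactone 5 (α-allylation, then half-reduction and alkyne homologation); the lactone comes from anti homoallylic alcohol 2 by hydroboration and oxidative lactonisation.
5. C2 and C3 are set by a catalytic enantioselective anti-crotylation of 3,4,5-trimethoxybenzyl alcohol. Ring order: aryl ring purchased, ring A (temporarily as the lactone, then step 6), ring B (step 7).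

Key step: step 7

Assumption: (S)-SEGPHOS is taken to be the ligand antipode that gives the (1S,2S) adduct in step 1; if the sense is the opposite, (R)-SEGPHOS is used and nothing else changes.

**Route**

Step 1
Reactants: 1 3,4,5-trimethoxybenzyl alcohol
Product: 2 (1S,2S)-2-methyl-1-(3,4,5-trimethoxyphenyl)but-3-en-1-ol
Conditions: [Ir(cod)Cl]2 (2.5 mol %), (S)-SEGPHOS (5 mol %), 4-cyano-3-nitrobenzoic acid (10 mol %), Cs2CO3 (20 mol %), but-3-en-2-yl acetate (2 equiv), THF, 90 °C
Reagents that add atoms: but-3-en-2-yl acetate, CC(OC(C)=O)C=C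
Why: Iridium-catalysed transfer-hydrogenative carbonyl crotylation, in which the alcohol is dehydrogenated in situ to the aldehyde and attacked by the (E)-σ-crotyliridium species through a closed chair transition state, so that the anti relationship comes from the chair and the absolute sense of both new centres (1S,2S) from the ligand antipode.

Step 2
Reactants: 2 (1S,2S)-2-methyl-1-(3,4,5-trimethoxyphenyl)but-3-en-1-ol
Product: 3 (1S,2S)-2-methyl-1-(3,4,5-trimethoxyphenyl)butane-1,4-diol
Conditions: 9-BBN (2.5 equiv), THF, 0 to 25 °C; then NaOH, H2O2, 0 °C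
Reagents that add atoms: hydrogen peroxide, OO
Why: Anti-Markovnikov hydroboration–oxidation of the monosubstituted alkene with the bulky borane should give the primary alcohol without touching the two stereocentres.

Step 3
Reactants: 3 (1S,2S)-2-methyl-1-(3,4,5-trimethoxyphenyl)butane-1,4-diol
Product: 4 (4S,5S)-4-methyl-5-(3,4,5-trimethoxyphenyl)oxolan-2-one
Conditions: TEMPO (0.2 equiv), PhI(OAc)2 (2.5 equiv), CH2Cl2, 25 °C
Reagents that add atoms: none
Why: Nitroxyl-catalysed oxidative lactonisation, in which the primary alcohol is oxidised selectively to the aldehyde, the benzylic hydroxyl closes the lactol and this is oxidised on to the γ-lactone, so the 4,5-trans relationship is carried over unchanged.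

Step 4
Reactants: 4 (4S,5S)-4-methyl-5-(3,4,5-trimethoxyphenyl)oxolan-2-one
Product: 5 (3S,4S,5S)-4-methyl-3-(prop-2-en-1-yl)-5-(3,4,5-trimethoxyphenyl)oxolan-2-one
Conditions: LiN(i-Pr)2 (LDA, 1.1 equiv), THF, −78 °C; allyl bromide, −78 to −40 °C
Reagents that add atoms: allyl bromide, C=CCBr
Why: Lactone enolate alkylation, with allyl bromide expected to enter anti to the neighbouring C4 methyl to give mainly the 3,4-trans isomer; this centre is flattened again in step 7, so its configuration is of no consequence.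

Step 5
Reactants: 5 (3S,4S,5S)-4-methyl-3-(prop-2-en-1-yl)-5-(3,4,5-trimethoxyphenyl)oxolan-2-one
Product: 7 (1S,2S,3S)-3-ethynyl-2-methyl-1-(3,4,5-trimethoxyphenyl)hex-5-en-1-ol, via lactol 6 (not isolated)
Conditions: i-Bu2AlH (1.1 equiv), CH2Cl2, −78 °C; then MeOH, K2CO3, dimethyl (1-diazo-2-oxopropyl)phosphonate, 0 to 25 °C
Reagents that add atoms: dimethyl (1-diazo-2-oxopropyl)phosphonate (Ohira–Bestmann reagent), CC(=O)C(=[N+]=[N-])P(=O)(OC)OC
Why: Half-reduction of the lactone to the lactol at low temperature followed in the same flask by Seyferth–Gilbert homologation of the ring-opened hydroxy aldehyde with the Ohira–Bestmann reagent; any epimerisation next to the aldehyde would be harmless.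

Step 6
Reactants: 7 (1S,2S,3S)-3-ethynyl-2-methyl-1-(3,4,5-trimethoxyphenyl)hex-5-en-1-ol
Product: 9 (1Z)-1-methoxy-3-[(3S,4S,5S)-4-methyl-3-(prop-2-en-1-yl)-5-(3,4,5-trimethoxyphenyl)oxolan-2-ylidene]propan-2-one, via hydroxy ynone 8 (not isolated)
Conditions: n-BuLi (2.1 equiv), THF, −78 °C; N,2-dimethoxy-N-methylacetamide, −78 to 0 °C; aq NH4Cl; then DBU (0.2 equiv), CH2Cl2, 25 °C
Reagents that add atoms: N,2-dimethoxy-N-methylacetamide, COCC(=O)N(C)OC
Why: Acylation of the lithium acetylide (as the alkoxide–acetylide dianion) by the Weinreb amide gives the ynone, and base-catalysed 5-exo-dig oxa-Michael addition of the C2 hydroxyl to its β-carbon then closes ring A as the exocyclic vinylogous ester; no stereocentre is formed and the double-bond geometry is inconsequential.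

Step 7
Reactants: 9 (1Z)-1-methoxy-3-[(3S,4S,5S)-4-methyl-3-(prop-2-en-1-yl)-5-(3,4,5-trimethoxyphenyl)oxolan-2-ylidene]propan-2-one
Product: 12 (2S,3S,3aR)-5-methoxy-3-methyl-3a-(prop-2-en-1-yl)-2-(3,4,5-trimethoxyphenyl)-3,3a-dihydro-1-benzofuran-6(2H)-one, via enaminone 10 (not isolated), via amino ketone 11 (not isolated)
Conditions: t-BuOCH(NMe2)2 (1.5 equiv), PhMe, 80 °C; evaporate; KN(SiMe3)2 (1.5 equiv), THF, −78 to 25 °C; AcOH, 25 °C
Reagents that add atoms: tert-butoxybis(dimethylamino)methane (Bredereck's reagent), CN(C)C(OC(C)(C)C)N(C)C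
Why: Proposed new method: a formal (5+1) annulation in which the formamide acetal first aminomethylenates the only active methylene of 9 (C5, between the ketone and OMe) to enaminone 10, a known ketone–formamide acetal condensation, and KN(SiMe3)2 then removes the single remaining acidic proton, the vinylogous γ-H at C3a, to give the cross-conjugated trienolate C3a=C7a–C7=C6(O−)–C5=C4. This oxido-hexatriene, which carries donor groups on both inner positions next to its termini, should close ring B by thermal disrotatory 6π-electrocyclisation (formally a 6-endo-trig vinylogous Michael closure) that forms C3a–C4, and amino ketone 11 should then lose dimethylamine by β-elimination on acidification to leave the C4=C5(OMe) enone. The closest known reaction types are the low-temperature electrocyclisation of oxido-hexatrienes to cyclohexenones, the electrocyclisation/amine-elimination benzannulation of dienyl enaminones, and the heteroatom version that turns 1,5-bis(amino)pentadienones into 4-pyranones and 4-pyridones. The new quaternary centre C3a is controlled by the adjacent C3 stereocentre: the C4 terminus should bond to the face of the planar furanoid dienolate opposite the C3 methyl (the C2 aryl is remote and pseudo-equatorial), which places allyl cis to methyl (3aR), and the transient C4 amino centre is erased. The step needs C-cyclisation at C3a with this facial sense, and the substrate secures the first part because O1 is locked in ring A as an ether, so the pyranone-forming O-closure is impossible, C3a–H is the only acidic site of 10, and the geometry of the exocyclic C7a=C7 bond is irrelevant once it becomes a rotatable single bond in the trienolate.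

**Compound list**

1 | 3,4,5-trimethoxybenzyl alcohol | COc1cc(CO)cc(OC)c1OC | starting material
2 | (1S,2S)-2-methyl-1-(3,4,5-trimethoxyphenyl)but-3-en-1-ol | O[C@H](c1cc(OC)c(OC)c(OC)c1)[C@H](C=C)C | intermediate
3 | (1S,2S)-2-methyl-1-(3,4,5-trimethoxyphenyl)butane-1,4-diol | O[C@H](c1cc(OC)c(OC)c(OC)c1)[C@H](CCO)C | intermediate
4 | (4S,5S)-4-methyl-5-(3,4,5-trimethoxyphenyl)oxolan-2-one | O1[C@H](c2cc(OC)c(OC)c(OC)c2)[C@H](CC1=O)C | intermediate
5 | (3S,4S,5S)-4-methyl-3-(prop-2-en-1-yl)-5-(3,4,5-trimethoxyphenyl)oxolan-2-one (3,4-trans; the C3 epimer serves equally) | O1[C@H](c2cc(OC)c(OC)c(OC)c2)[C@H]([C@H](CC=C)C1=O)C | intermediate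
6 | (3S,4S,5S)-4-methyl-3-(prop-2-en-1-yl)-5-(3,4,5-trimethoxyphenyl)oxolan-2-ol (lactol, anomer mixture) | O1[C@H](c2cc(OC)c(OC)c(OC)c2)[C@H]([C@H](CC=C)C1O)C | intermediate (not isolated)
7 | (1S,2S,3S)-3-ethynyl-2-methyl-1-(3,4,5-trimethoxyphenyl)hex-5-en-1-ol | O[C@H](c1cc(OC)c(OC)c(OC)c1)[C@H]([C@H](CC=C)C#C)C | intermediate
8 | (5S,6S,7S)-7-hydroxy-1-methoxy-6-methyl-5-(prop-2-en-1-yl)-7-(3,4,5-trimethoxyphenyl)hept-3-yn-2-one | O[C@H](c1cc(OC)c(OC)c(OC)c1)[C@H]([C@H](CC=C)C#CC(=O)COC)C | intermediate (not isolated)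
9 | (1Z)-1-methoxy-3-[(3S,4S,5S)-4-methyl-3-(prop-2-en-1-yl)-5-(3,4,5-trimethoxyphenyl)oxolan-2-ylidene]propan-2-one | O1[C@H](c2cc(OC)c(OC)c(OC)c2)[C@H]([C@H](CC=C)/C1=C/C(=O)COC)C | intermediate
10 | (3Z)-4-(dimethylamino)-3-methoxy-1-[(2Z,3S,4S,5S)-4-methyl-3-(prop-2-en-1-yl)-5-(3,4,5-trimethoxyphenyl)oxolan-2-ylidene]but-3-en-2-one | O1[C@H](c2cc(OC)c(OC)c(OC)c2)[C@H]([C@H](CC=C)/C1=C/C(=O)/C(OC)=C/N(C)C)C | intermediate (not isolated)
11 | (2S,3S,3aR)-4-(dimethylamino)-5-methoxy-3-methyl-3a-(prop-2-en-1-yl)-2-(3,4,5-trimethoxyphenyl)-3,3a,4,5-tetrahydro-1-benzofuran-6(2H)-one (C4/C5 epimer mixture) | C=CC[C@@]12C(N(C)C)C(OC)C(=O)C=C1O[C@H](c1cc(OC)c(OC)c(OC)c1)[C@H]2C | intermediate (not isolated)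
12 | (2S,3S,3aR)-5-methoxy-3-methyl-3a-(prop-2-en-1-yl)-2-(3,4,5-trimethoxyphenyl)-3,3a-dihydro-1-benzofuran-6(2H)-one | C=CC[C@@]12C=C(OC)C(=O)C=C1O[C@H](c1cc(OC)c(OC)c(OC)c1)[C@H]2C | target

**Step count and risks**

Total steps: 7. Longest linear sequence: 7 steps.

Steps most likely to fail:

1. Step 7 (proposed new method). The trienolate may fail to electrocyclise and simply return 10 on quench, or C4 may bond to the wrong face of C3a (poor facial selectivity). The fallback uses known chemistry, sets out from 5 and comes back at 12, closing ring B with normal aldol polarity. Lactone 5 is deprotonated with LDA and treated with monomeric formaldehyde, which should enter anti to the C4 methyl and give (3R,4S,5S)-3-(hydroxymethyl)-4-methyl-3-(prop-2-en-1-yl)-5-(3,4,5-trimethoxyphenyl)oxolan-2-one F1. Silylation (t-BuMe2SiCl, imidazole) gives the silyl ether F2. The half-reduction/Seyferth–Gilbert sequence of step 5 gives the alkynol F3, and the acetylide acylation/oxa-Michael sequence of step 6 gives the silylated vinylogous ester F4. n-Bu4NF frees the primary alcohol F5 and Dess–Martin periodinane gives the aldehyde F6. K2CO3 in MeOH then effects the intramolecular aldol condensation of the C5 methylene (the only enolisable position) with the C4 aldehyde, and dehydration gives 12. In this variant C3a is set by a lactone enolate aldol and the ring closure is an ordinary 6-(enolexo)-exo-trig aldol condensation.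

2. Step 5. The lactol may open only sluggishly to the aldehyde, so homologation stalls, or the lactone may be over-reduced to the diol. The fallback sets out from 5 and comes back at 9 (it also replaces step 6) by a Claisen condensation/cyclodehydration approach. MeLi (1.05 equiv, THF, −78 °C) adds once to the lactone to give (3S,4S,5S)-5-hydroxy-4-methyl-3-(prop-2-en-1-yl)-5-(3,4,5-trimethoxyphenyl)pentan-2-one F7. Et3SiCl/imidazole gives the silyl ether F8. Kinetic deprotonation of the methyl ketone with LDA and Claisen condensation with methyl methoxyacetate gives the β-diketone F9. TsOH in MeOH/CH2Cl2 then removes the silyl group, and hemiketalisation of the C2 hydroxyl onto the nearer carbonyl followed by dehydration gives 9.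

3. Step 1. Anti/syn and enantiocontrol may erode with this electron-rich benzylic alcohol, for example through reversible dehydrogenation or uncatalysed background addition. The fallback sets out from 1 and comes back at 2 with a stoichiometric, reagent-controlled crotylation. MnO2 (CH2Cl2) gives 3,4,5-trimethoxybenzaldehyde F10. Crotylboration with (E)-crotyl-B(Ipc)2 (from trans-2-butene, n-BuLi/KOt-Bu, (−)-Ipc2BOMe and BF3·OEt2, −78 °C; NaOH/H2O2 work-up) should then give the anti (1S,2S) alcohol 2 through the chair transition state of the allylborane.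

**Further compounds**

F1 | step 7 | (3R,4S,5S)-3-(hydroxymethyl)-4-methyl-3-(prop-2-en-1-yl)-5-(3,4,5-trimethoxyphenyl)oxolan-2-one | O1[C@H](c2cc(OC)c(OC)c(OC)c2)[C@H]([C@](CC=C)(CO)C1=O)C
F2 | step 7 | (3R,4S,5S)-3-{[(tert-butyldimethylsilyl)oxy]methyl}-4-methyl-3-(prop-2-en-1-yl)-5-(3,4,5-trimethoxyphenyl)oxolan-2-one | O1[C@H](c2cc(OC)c(OC)c(OC)c2)[C@H]([C@](CC=C)(CO[Si](C)(C)C(C)(C)C)C1=O)C
F3 | step 7 | (1S,2S,3S)-3-{[(tert-butyldimethylsilyl)oxy]methyl}-3-ethynyl-2-methyl-1-(3,4,5-trimethoxyphenyl)hex-5-en-1-ol | O[C@H](c1cc(OC)c(OC)c(OC)c1)[C@H]([C@](CC=C)(CO[Si](C)(C)C(C)(C)C)C#C)C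
F4 | step 7 | 1-[(3R,4S,5S)-3-{[(tert-butyldimethylsilyl)oxy]methyl}-4-methyl-3-(prop-2-en-1-yl)-5-(3,4,5-trimethoxyphenyl)oxolan-2-ylidene]-3-methoxypropan-2-one (E/Z mixture) | O1[C@H](c2cc(OC)c(OC)c(OC)c2)[C@H]([C@](CC=C)(CO[Si](C)(C)C(C)(C)C)C1=CC(=O)COC)C
F5 | step 7 | 1-[(3R,4S,5S)-3-(hydroxymethyl)-4-methyl-3-(prop-2-en-1-yl)-5-(3,4,5-trimethoxyphenyl)oxolan-2-ylidene]-3-methoxypropan-2-one (E/Z mixture) | O1[C@H](c2cc(OC)c(OC)c(OC)c2)[C@H]([C@](CC=C)(CO)C1=CC(=O)COC)C
F6 | step 7 | (3S,4S,5S)-2-(3-methoxy-2-oxopropylidene)-4-methyl-3-(prop-2-en-1-yl)-5-(3,4,5-trimethoxyphenyl)oxolane-3-carbaldehyde (E/Z mixture) | O1[C@H](c2cc(OC)c(OC)c(OC)c2)[C@H]([C@](CC=C)(C=O)C1=CC(=O)COC)C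
F7 | step 5 | (3S,4S,5S)-5-hydroxy-4-methyl-3-(prop-2-en-1-yl)-5-(3,4,5-trimethoxyphenyl)pentan-2-one | O[C@H](c1cc(OC)c(OC)c(OC)c1)[C@H]([C@H](CC=C)C(C)=O)C
F8 | step 5 | (3S,4S,5S)-4-methyl-3-(prop-2-en-1-yl)-5-[(triethylsilyl)oxy]-5-(3,4,5-trimethoxyphenyl)pentan-2-one | CC[Si](CC)(CC)O[C@H](c1cc(OC)c(OC)c(OC)c1)[C@H]([C@H](CC=C)C(C)=O)C
F9 | step 5 | (5S,6S,7S)-1-methoxy-6-methyl-5-(prop-2-en-1-yl)-7-[(triethylsilyl)oxy]-7-(3,4,5-trimethoxyphenyl)heptane-2,4-dione | CC[Si](CC)(CC)O[C@H](c1cc(OC)c(OC)c(OC)c1)[C@H]([C@H](CC=C)C(=O)CC(=O)COC)C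
F10 | step 1 | 3,4,5-trimethoxybenzaldehyde | COc1cc(C=O)cc(OC)c1OC
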